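The numbers in the tables are calculated for substances that don't exist, noise included.

In a one-step world the Q that goes would appear as X, and one rate constant would describe the flask. The teal run says otherwise: at 2.50 min Q is read at 0%, yet X stands at 9.3% and L at 82.6%. So for the next run we must decide how long to leave L to turn over, and whether the larger charge asks for anything else.

in all of them: E 200 mM (held)

|  | Q | remark | time |
|---|---|---|---|
| teal | 2 M | run made earlier |  |
| winter | 3.0 M |  | 10 min |
| dawn | 3.0 M |  | 15 min |

teal run (percent of the Q charged)

| time / min | Q / % | L / % | X / % | D / % |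
|---|---|---|---|---|
| 1.00 | 17.6 | 79.3 | 2.0 | 3.6 |
| 1.50 | 7.4 | 87.9 | 3.8 | 3.8 |
| 2.50 | 0 | 82.6 | 9.3 | 7.8 |
| 4.00 | 0.9 | 72.6 | 19.8 | 7.7 |
| 8.00 | 0.9 | 46.4 | 46.6 | 6.6 |
| 12.0 | 0 | 30.5 | 64.4 | 3.7 |

(standard deviation of a reading: 1 percentage point)

- at the start none of E is in solution

- which of these there is most of at the end, counted by the Q in it, winter (D / L / Q / X)
- which of these there is most of at the end, counted by the Q in it, dawn (D / L / Q / X)
- the largest of these amounts at the end, in percent of the Q charged, winter
- the largest of these amounts at the end, in percent of the Q charged, dawn

In teal, L falls at 0.112 min⁻¹ from 4.00 min to 8.00 min and at 0.105 min⁻¹ from there to 12.0 min. The whole span gives 0.108 min⁻¹, which we call the L clock, a pseudo-first-order constant at held E, with a half-life of 6.39 min. At teal's last reading D is 0.121 of L, and we take X as the remainder of the charge. At held E, such a clock gives the same fractions at any charge. The larger charge may strain the uptake of E during the first step, but teal's Q was read at 0% by 2.50 min, shorter than the half-life, so we start from teal's L at 4.00 min. Winter then has L at 37.9% and X at 57.5%, and dawn has L at 22.0% and X at 75.3%. X leads L in winter, but this reckoning takes the fractions to be the same at any charge, so it cannot tell us whether 3.0 M asks for anything else. We charge it and let the flasks show that; on the reckoning, dawn's longer time buys 18 percentage points of X.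

The forecast gives X in both flasks, at 58%, above our winter figure, and 75%, below our dawn figure, and says of gas uptake “that would delay things only slightly”. The flasks give X at 55.8% with L at 39.0% in winter, and X at 73.5% with L at 23.4% in dawn.

    Q + G → L (k = 0.172 L mol⁻¹ s⁻¹)
    G + L → D (k = 0.00864 L mol⁻¹ s⁻¹)
    G + D → X (k = 0.0738 L mol⁻¹ s⁻¹)
    E ⇌ G, rate k4*(csat - [G]) (kL = 1.31 s⁻¹)

Neither flask has come to rest: winter still holds L at 39.0%, and dawn holds it at 23.4%. Ten times winter's time adds 14.1 half-lives of the L clock, and X reaches >99.9%, with dawn, left ten times its own time, at >99.9%. The time is what remains to be spent. G, the E in solution, stands at 0.197 M of 200 mM at winter's end. Moving teal's charge to winter's shifts X from 64.5% to 64.0%, while moving the time instead takes it to 56.4%.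

For dawn read at 1.0 h, the L clock from the same start leaves L at 0.168% and X at 99.8%. The computed flask holds L at 0.222% and X at 99.7%.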